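The constants are invented; the run is a simulation.

The meeting began at late times. The first speaker noted that 38.5 mM of solid reagent stands against 35 mM of left-handed substrate, at one partner per product, so the charge exceeds what the left-handed route needs by 3.50 mM, which says little about the moment in question:

left-handed substrate 35 mM; solid reagent 38.5 mM; free catalyst 0.35 mM; right-handed substrate 35 mM

- the form that holds most of the catalyst when 20% of the left-handed substrate and right-handed substrate together are converted (catalyst intermediate B / free catalyst / catalyst intermediate A)
- its share of the catalyst then
- apparent order in free catalyst when 20% of the left-handed substrate and right-handed substrate together are converted (percent change of the rate of making left-handed product for one percent more free catalyst charged)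

- free catalyst is single-handed; left-handed substrate and right-handed substrate are mirror images of each other, charged as a racemate, each of them at the stated concentration
- solid, in amounts per volume of the solution: solid reagent
- at the start none of the solid reagent is in solution
- charge of left-handed substrate (flask): 35 mM

    free catalyst + right-handed substrate ⇌ catalyst intermediate B (K1 = 6.0 M⁻¹, k1 = 1700 M⁻¹ s⁻¹)
    free catalyst + left-handed substrate ⇌ catalyst intermediate A (K2 = 190 M⁻¹, k2 = 1900 M⁻¹ s⁻¹)
    partner + catalyst intermediate A → free catalyst + left-handed product (k3 = 170 M⁻¹ s⁻¹)
    solid reagent ⇌ partner, rate k4*(cs4 - [partner]) while solid is left; crystals form when [partner] > cs4 (cs4 = 20 mM, k4 = 0.080 s⁻¹)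
    partner + catalyst intermediate B → free catalyst + right-handed product (k5 = 3.0 M⁻¹ s⁻¹)

The second speaker counted turnovers. The conversion asked for is 14.0 mM, and the selectivity factor, with both bindings taken at equilibrium, is 1790, in favour of the left-handed route. So this flask then has c(left-handed substrate) at 21.0 mM, and each catalyst has made 40.0 turnovers.

The third speaker argued that catalyst intermediate A falls back at 10.0 s⁻¹ and goes forward with partner, so its ratio to free catalyst is the binding rate over the sum of these two exits. With partner at solubility that ratio is 2.98. Balancing dissolution against consumption gives c(partner) 13.1 mM, which raises the ratio to 3.26, and a second pass gives 13.0 mM. The speaker therefore named catalyst intermediate A as the resting state, with 73.0%.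

The first speaker asked whether the balance has time to form. Partner relaxes towards the balance in about 8.10 s. A turnover takes 0.622 s, so the count needs 24.9 s, longer than that relaxation. Dissolved material then comes to 27.0 mM, less than the charge, so by this reckoning 11.5 mM of solid remains at that moment.

The meeting agreed to watch the supply fraction, c(partner) over its solubility at this balance, 64.8%. At this balance the rate follows catalyst times partner and also equals the dissolution coefficient times the gap to solubility. So, neglecting the small shift in share, the apparent order in free catalyst equals that fraction, 0.648.

The forecast gave catalyst intermediate A at 73% (69% to 77%) and an order of 0.64 (0.52 to 0.78), with the remark: “Partner does not saturate.”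

The flask gives catalyst intermediate A at 73.2%, with an order of 0.63.

This flask reaches that conversion at 31.1 s, making left-handed product at 0.544 mM s⁻¹, and the supply fraction puts the rate at 0.563 mM s⁻¹. In the second flask, with twice the free catalyst, the same fraction puts the time to that conversion at a factor of 0.638, and that flask gives 0.682.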